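**Plan**

1. Numbering: cyclopentane C1 (ring fusion, CH3), C2, C3, C4 (C(OH)i-Pr), C5 (ring-fusion CH); the cycloheptane continues C6 (O-angeloyl), C7 (CH2), C8 (epoxide C with CH3), C9 (epoxide CH), C10 (CHOH, bonded to C1). β is the face of the C1 methyl and C4 hydroxyl; α is the face of H5 and of the oxygens on C6, C8/C9 and C10.
2. Retrosynthesis: the epoxide oxygen and the angelate are removed, C5–H/C6–O goes back to a C5=C6 alkene and the C8 methyl to an ester on a C8=C9 alkene. The seven-membered ring then has two alkenes on either side of the C7 methylene with the adjacent stereocentres C1 and C10 opposite, a cyclohepta-1,4-diene. It is cut at C1–C10 and C7–C8, as the Cope product of a cis-divinylcyclopropane from a vinylcarbenoid (C8–C10) and a 1-vinylcyclopentene (C1–C7).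
3. Forward: the five-membered ring is made first by ozonolysis and aldol ring contraction of (S)-terpinen-4-ol, followed by methylenation (steps 1–4). The diazo partner is made in steps 5–6, the seven-membered ring closes in step 7, and steps 8–13 adjust C5/C6, the C8 substituent and the C8–C9 epoxide.
4. Stereochemistry: C4 comes from the chiral pool. C1 and C10 come from the chiral dirhodium catalyst (cyclopropane) relayed through the boat Cope transition state. C5 and C6 come from syn hydroboration on the α-face, and C8 and C9 from epoxidation directed by the C10 hydroxyl.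

Key step: step 7

Assumption: (S)-(+)-terpinen-4-ol is used enantiomerically pure, and the carbenoid ester is ethyl (a spectator that is later reduced to the C8 methyl group).

**Step 1**
Reactants: 1 (S)-terpinen-4-ol
Product: 2 (S)-terpinen-4-ol triethylsilyl ether
Conditions: TESOTf, 2,6-lutidine, CH2Cl2, 0 °C
Reagents that add atoms: triethylsilyl trifluoromethanesulfonate, CC[Si](CC)(CC)OS(=O)(=O)C(F)(F)F
Why: Silylation of the hindered tertiary alcohol with a silyl triflate and a non-nucleophilic base is routine and leaves C4 untouched; the silyl ether later prevents O–H insertion by the carbenoid and retro-aldol cleavage.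

**Step 2**
Reactants: 2 (S)-terpinen-4-ol triethylsilyl ether
Product: 4 (3S)-6-oxo-3-(propan-2-yl)-3-(triethylsilyloxy)heptanal, via ozonide 3 (not isolated)
Conditions: O3, CH2Cl2, −78 °C; then PPh3, −78 °C → rt
Reagents that add atoms: ozone, [O-][O+]=O
Why: Ozonolysis of the only alkene with reductive work-up (phosphine reduction of the ozonide) should give the 1,6-keto aldehyde without touching the silyl ether.

**Step 3**
Reactants: 4 (3S)-6-oxo-3-(propan-2-yl)-3-(triethylsilyloxy)heptanal
Product: 6 (5R)-2-methyl-5-(propan-2-yl)-5-(triethylsilyloxy)cyclopent-1-ene-1-carbaldehyde, via aldol adduct 5 (not isolated)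
Conditions: piperidine (0.2 equiv), AcOH (0.2 equiv), toluene, rt → 60 °C
Reagents that add atoms: none
Why: Intramolecular aldol condensation under piperidinium acetate catalysis: the enamine of the aldehyde attacks the methyl ketone (five-membered ring closure) and the aldol dehydrates to the tetrasubstituted enal, the classical ring contraction of keto aldehydes from 1-methylcyclohexenes, run buffered so that the β-silyloxy group is not eliminated.

**Step 4**
Reactants: 6 (5R)-2-methyl-5-(propan-2-yl)-5-(triethylsilyloxy)cyclopent-1-ene-1-carbaldehyde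
Product: 7 triethyl{[(1R)-2-ethenyl-3-methyl-1-(propan-2-yl)cyclopent-2-en-1-yl]oxy}silane (diene, carbons C1–C7)
Conditions: Ph3PCH3Br, KOt-Bu, THF, 0 °C → rt
Reagents that add atoms: methyltriphenylphosphonium bromide (as its ylide), C[P+](c1ccccc1)(c1ccccc1)c1ccccc1.[Br-]
Why: Wittig methylenation of the aldehyde, which in an enal proceeds by 1,2-addition, should give the 1-vinylcyclopentene without disturbing C4.

**Step 5**
Reactants: 8 (tert-butyldimethylsilyloxy)acetaldehyde; 9 ethyl diazoacetate
Product: 10 ethyl 4-(tert-butyldimethylsilyloxy)-2-diazo-3-hydroxybutanoate (racemic)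
Conditions: DBU (0.15 equiv), MeCN, rt
Reagents that add atoms: none
Why: Base-catalysed aldol-type addition of the nucleophilic diazo carbon of the diazoacetate to the aldehyde is a standard route to β-hydroxy-α-diazo esters.

**Step 6**
Reactants: 10 ethyl 4-(tert-butyldimethylsilyloxy)-2-diazo-3-hydroxybutanoate
Product: 12 ethyl (E)-4-(tert-butyldimethylsilyloxy)-2-diazobut-3-enoate (carbons C8–C10), via dichlorophosphate 11 (not isolated)
Conditions: POCl3, Et3N, CH2Cl2, 0 °C
Reagents that add atoms: none
Why: Dehydration of the β-hydroxy-α-diazo ester through its dichlorophosphate (E2 loss of a C4 hydrogen, the established POCl3/Et3N route to vinyldiazoacetates) should give the conjugated trans enol ether, the geometry that later places the C10 oxygen outward in the Cope transition state.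

**Step 7**
Reactants: 7 triethyl{[(1R)-2-ethenyl-3-methyl-1-(propan-2-yl)cyclopent-2-en-1-yl]oxy}silane; 12 ethyl (E)-4-(tert-butyldimethylsilyloxy)-2-diazobut-3-enoate
Product: 14 ethyl 10α-(tert-butyldimethylsilyloxy)-1β-methyl-4α-(propan-2-yl)-4β-(triethylsilyloxy)bicyclo[5.3.0]deca-5,8-diene-8-carboxylate (plan numbering; 1S,4R,10R), via divinylcyclopropane 13 (not isolated)
Conditions: Rh2(S-DOSP)4 (1 mol %; DOSP = N-(4-dodecylbenzenesulfonyl)prolinate), hexanes, −40 °C → rt, slow addition of 12 (1.5 equiv); then 70 °C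
Reagents that add atoms: none
Why: The dirhodium tetracarboxylate decomposes 12 to a donor/acceptor vinylcarbenoid that cyclopropanates the unhindered terminal vinyl group of 7 (new bonds C7–C8 and C6–C8), placing the silyloxyvinyl group cis to the cyclopentenyl group and the ester trans, so that cis-divinylcyclopropane 13 results. 13 then undergoes a Cope ([3,3]) rearrangement through a boat transition state in which C1–C10 forms as C6–C8 breaks; this pericyclic closure of the cis-held 1,5-diene makes the seven-membered ring as a cyclohepta-1,4-diene (C5=C6 and C8=C9). The closest known reaction type is the tandem cyclopropanation/Cope rearrangement (formal (4+3) cycloaddition) of vinyldiazoacetates with 1-vinylcycloalkenes under chiral dirhodium prolinate catalysis, including cases that create a quaternary carbon at the ring fusion. The two new stereocentres C1 and C10 are fixed together: their absolute sense follows the catalyst-controlled face of cyclopropanation (the S catalyst is chosen because the R catalyst is known to give the opposite cyclopropane sense with monosubstituted alkenes, which here would map to the enantiomeric C1/C10 pair), and their relative sense follows the boat geometry, in which the E-silyloxy group and C2 point outward and the C1 methyl and H10 inward, so that O10 ends trans to the C1 methyl. The step needs chemoselectivity for the vinyl group over the tetrasubstituted ring alkene, the allylic C–H bonds and the enol ether of a second molecule of 12 (secured by steric access, slow addition of 12 and a hydrocarbon solvent that suppresses vinylogous attack), cis selectivity in the cyclopropanation (inherent to donor/acceptor carbenoids) and reagent control over the remote C4 centre. The inward methyl and the isopropyl group next to C5 crowd the boat, hence the warming after the addition.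

**Step 8**
Reactants: 14 ethyl 10α-(tert-butyldimethylsilyloxy)-1β-methyl-4α-(propan-2-yl)-4β-(triethylsilyloxy)bicyclo[5.3.0]deca-5,8-diene-8-carboxylate
Product: 16 ethyl 6α-hydroxy-5α-H (trans-fused) 10α-(tert-butyldimethylsilyloxy)-1β-methyl-4α-(propan-2-yl)-4β-(triethylsilyloxy)bicyclo[5.3.0]dec-8-ene-8-carboxylate, via alkylborane 15 (not isolated)
Conditions: BH3·THF (3 equiv), THF, 0 °C → rt; then 30% H2O2, aq NaOAc, 0 °C → rt
Reagents that add atoms: hydrogen peroxide, OO
Why: Hydroboration–oxidation: borane should add syn across the electron-rich C5=C6 alkene (boron on the less substituted C6) in preference to the electron-poor enoate, and from the α-face because the β-face of C5 is flanked by both the angular C1 methyl and the C4 silyloxy group (as in 5-ene steroids, which give 5α,6α products), so that oxidation with retention sets H5 and the C6 hydroxyl α and the ring fusion trans.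

**Step 9**
Reactants: 16 ethyl 6α-hydroxy ester
Product: 17 6α-hydroxy-8-(hydroxymethyl) compound (C8=C9 alkene; 10α-OTBS; 4β-OTES; 5α-H)
Conditions: i-Bu2AlH (3.5 equiv), CH2Cl2, −78 → 0 °C
Reagents that add atoms: none
Why: 1,2-Reduction of the conjugated ester by the aluminium hydride should give the primary allylic alcohol and leave the alkene and silyl ethers intact.

**Step 10**
Reactants: 17 6α-hydroxy-8-(hydroxymethyl) compound
Product: 19 6α-hydroxy-8-methyl compound (C8=C9 alkene; 10α-OTBS; 4β-OTES; 5α-H), via allylic sulfate 18 (not isolated)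
Conditions: SO3·pyridine (1.2 equiv), THF, 0 °C; then LiAlH4, 0 °C → rt
Reagents that add atoms: none
Why: Selective sulfation of the primary allylic hydroxyl followed by hydride displacement of the allylic sulfate (deoxygenation without allylic transposition) should give the C8 methyl group, the hindered secondary C6 alkoxide being inert.

**Step 11**
Reactants: 19 6α-hydroxy-8-methyl compound; 20 angelic acid [(Z)-2-methylbut-2-enoic acid]
Product: 22 6α-angelate of 19 (10α-OTBS; 4β-OTES), via mixed anhydride 21 (not isolated)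
Conditions: 20, 2,4,6-trichlorobenzoyl chloride, Et3N, toluene, rt; then 19, 80 °C
Reagents that add atoms: none
Why: Yamaguchi-type esterification through the mixed 2,4,6-trichlorobenzoic anhydride without a nucleophilic catalyst, conditions known to transfer the angeloyl group without Z to E isomerisation, should acylate the only free hydroxyl (C6).

**Step 12**
Reactants: 22 6α-angelate bis-silyl ether
Product: 23 6α-angeloyloxy-4β,10α-diol with the C8=C9 alkene
Conditions: HF·pyridine, pyridine, THF, 0 °C → rt
Reagents that add atoms: none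
Why: Fluoride cleavage of both silyl ethers under buffered, non-basic conditions should free the C4 and C10 hydroxyls without isomerising or cleaving the angelate or ionising the allylic alcohol.

**Step 13**
Reactants: 23 6α-angeloyloxy-4β,10α-diol
Product: 24 target
Conditions: VO(acac)2 (5 mol %), t-BuOOH, CH2Cl2, 0 °C → rt
Reagents that add atoms: tert-butyl hydroperoxide, CC(C)(C)OO
Why: Hydroxyl-directed vanadium-catalysed epoxidation: the vanadate ester of the allylic C10 hydroxyl should deliver oxygen to the syn (α) face of the C8=C9 alkene, setting C8 and C9, while the electron-poor angelate alkene and the remote C4 hydroxyl do not interfere.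

**Compound list**

1 | (S)-terpinen-4-ol [(1S)-4-methyl-1-(propan-2-yl)cyclohex-3-en-1-ol] | CC1=CC[C@](O)(C(C)C)CC1 | starting material
2 | (S)-terpinen-4-ol triethylsilyl ether | CC1=CC[C@](O[Si](CC)(CC)CC)(C(C)C)CC1 | intermediate
3 | ozonide (1,2,4-trioxolane across the former ring alkene) of 2 | CC12OOC(O1)C[C@](O[Si](CC)(CC)CC)(C(C)C)CC2 | intermediate
4 | (3S)-6-oxo-3-(propan-2-yl)-3-(triethylsilyloxy)heptanal | O=CC[C@](O[Si](CC)(CC)CC)(C(C)C)CCC(C)=O | intermediate
5 | aldol adduct, (5R)-2-hydroxy-2-methyl-5-(propan-2-yl)-5-(triethylsilyloxy)cyclopentane-1-carbaldehyde (C1/C2 mixture) | O=CC1C(C)(O)CC[C@@]1(O[Si](CC)(CC)CC)C(C)C | intermediate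
6 | (5R)-2-methyl-5-(propan-2-yl)-5-(triethylsilyloxy)cyclopent-1-ene-1-carbaldehyde | O=CC1=C(C)CC[C@@]1(O[Si](CC)(CC)CC)C(C)C | intermediate
7 | triethyl{[(1R)-2-ethenyl-3-methyl-1-(propan-2-yl)cyclopent-2-en-1-yl]oxy}silane | C=CC1=C(C)CC[C@@]1(O[Si](CC)(CC)CC)C(C)C | intermediate
8 | (tert-butyldimethylsilyloxy)acetaldehyde | O=CCO[Si](C)(C)C(C)(C)C | starting material
9 | ethyl diazoacetate | CCOC(=O)C=[N+]=[N-] | starting material
10 | ethyl 4-(tert-butyldimethylsilyloxy)-2-diazo-3-hydroxybutanoate (racemic) | CCOC(=O)C(=[N+]=[N-])C(O)CO[Si](C)(C)C(C)(C)C | intermediate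
11 | ethyl 4-(tert-butyldimethylsilyloxy)-3-(dichlorophosphoryloxy)-2-diazobutanoate | CCOC(=O)C(=[N+]=[N-])C(OP(=O)(Cl)Cl)CO[Si](C)(C)C(C)(C)C | intermediate
12 | ethyl (E)-4-(tert-butyldimethylsilyloxy)-2-diazobut-3-enoate | CCOC(=O)C(=[N+]=[N-])/C=C/O[Si](C)(C)C(C)(C)C | intermediate
13 | ethyl (1R,2S)-1-[(E)-2-(tert-butyldimethylsilyloxy)ethenyl]-2-[(5R)-2-methyl-5-(propan-2-yl)-5-(triethylsilyloxy)cyclopent-1-en-1-yl]cyclopropane-1-carboxylate (vinyl groups cis) | CCOC(=O)[C@]1(/C=C/O[Si](C)(C)C(C)(C)C)C[C@H]1C1=C(C)CC[C@@]1(O[Si](CC)(CC)CC)C(C)C | intermediate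
14 | ethyl 10α-(tert-butyldimethylsilyloxy)-1β-methyl-4α-(propan-2-yl)-4β-(triethylsilyloxy)bicyclo[5.3.0]deca-5,8-diene-8-carboxylate (1S,4R,10R) | C1C(C(=O)OCC)=C[C@@H](O[Si](C)(C)C(C)(C)C)[C@@]2(C)CC[C@@](O[Si](CC)(CC)CC)(C(C)C)C2=C1 | intermediate
15 | 6α-boryl (BH2) adduct of 14 with 5α-H | B[C@H]1CC(C(=O)OCC)=C[C@@H](O[Si](C)(C)C(C)(C)C)[C@@]2(C)CC[C@@](O[Si](CC)(CC)CC)(C(C)C)[C@H]12 | intermediate
16 | ethyl 6α-hydroxy-5α-H-10α-(tert-butyldimethylsilyloxy)-1β-methyl-4α-(propan-2-yl)-4β-(triethylsilyloxy)bicyclo[5.3.0]dec-8-ene-8-carboxylate | O[C@H]1CC(C(=O)OCC)=C[C@@H](O[Si](C)(C)C(C)(C)C)[C@@]2(C)CC[C@@](O[Si](CC)(CC)CC)(C(C)C)[C@H]12 | intermediate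
17 | 6α-hydroxy-8-(hydroxymethyl) analogue of 16 | O[C@H]1CC(CO)=C[C@@H](O[Si](C)(C)C(C)(C)C)[C@@]2(C)CC[C@@](O[Si](CC)(CC)CC)(C(C)C)[C@H]12 | intermediate
18 | pyridinium salt of the primary allylic sulfate of 17 | O[C@H]1CC(COS(=O)(=O)[O-])=C[C@@H](O[Si](C)(C)C(C)(C)C)[C@@]2(C)CC[C@@](O[Si](CC)(CC)CC)(C(C)C)[C@H]12.c1cc[nH+]cc1 | intermediate
19 | 6α-hydroxy-8-methyl compound (C8=C9; 10α-OTBS; 4β-OTES; 5α-H) | O[C@H]1CC(C)=C[C@@H](O[Si](C)(C)C(C)(C)C)[C@@]2(C)CC[C@@](O[Si](CC)(CC)CC)(C(C)C)[C@H]12 | intermediate
20 | angelic acid [(Z)-2-methylbut-2-enoic acid] | C/C=C(/C)C(=O)O | starting material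
21 | angeloyl 2,4,6-trichlorobenzoyl anhydride | C/C=C(/C)C(=O)OC(=O)c1c(Cl)cc(Cl)cc1Cl | intermediate
22 | 6α-angelate of 19 | C/C=C(/C)C(=O)O[C@H]1CC(C)=C[C@@H](O[Si](C)(C)C(C)(C)C)[C@@]2(C)CC[C@@](O[Si](CC)(CC)CC)(C(C)C)[C@H]12 | intermediate
23 | 6α-angeloyloxy-4β,10α-dihydroxy compound with the C8=C9 alkene | C/C=C(/C)C(=O)O[C@H]1CC(C)=C[C@@H](O)[C@@]2(C)CC[C@@](O)(C(C)C)[C@H]12 | intermediate
24 | target | C/C=C(/C)C(=O)O[C@H]1C[C@@]2(C)O[C@H]2[C@@H](O)[C@@]2(C)CC[C@@](O)(C(C)C)[C@H]12 | target

**Step count**

Total: 13 steps. Longest linear sequence: 11 steps (steps 1–4 and 7–13); steps 5–6 make the diazo partner.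

**Steps most likely to fail**

Step 7. The electron-rich silyloxyvinyl carbenoid, or its diazo precursor 12, may be lost to self-cyclopropanation, vinylogous capture or cyclisation to a pyrazole before it meets the hindered vinyl group. The cyclopropane may also form with poor control relative to C4. The fallback sets out from 7 and 9 and comes back at 14, using a less donating and more robust enol ester carbenoid. Ethyl diazoacetate 9 and commercial 2-oxoethyl benzoate would give, by the operations of steps 5 and 6, ethyl 4-(benzoyloxy)-2-diazo-3-hydroxybutanoate F1, its dichlorophosphate F2 (not isolated) and ethyl (E)-4-(benzoyloxy)-2-diazobut-3-enoate F3. The same dirhodium catalyst would add F3 to 7 to give the benzoyloxyvinyl cis-divinylcyclopropane F4 and, after Cope rearrangement, the 10α-benzoate F5. Ethanolysis of the benzoate (K2CO3, EtOH), which cannot alter the ethyl ester, would give the 10α-alcohol F6, and TBSOTf/2,6-lutidine would return 14.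

Step 8. Borane may approach C5=C6 from the β-face, because the α-face lies on the concave side of the folded cycloheptadiene next to the C4 isopropyl group, which would give the cis-fused 6β-alcohol. Slow reaction at the hindered alkene may also allow reduction of the enoate. The fallback sets out from 14 and comes back at 16; it sets C5 and C6 in separate, hydroxyl-directed operations.
- Selective cleavage of the tertiary triethylsilyl ether (PPTS, EtOH, 0 °C) would give the 4β-alcohol F7.
- VO(acac)2/t-BuOOH epoxidation directed by the C4 hydroxyl would give the 5β,6β-epoxide F8.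
- Reductive opening with Cp2TiCl (trivalent titanium, from Cp2TiCl2 and Zn) and 1,4-cyclohexadiene should cleave the C5–O bond homolytically and transfer hydrogen to C5 anti to the titanium alkoxides, giving the trans-fused 6β-alcohol F9.
- Dess–Martin oxidation would give the 6-ketone F10.
- Reduction with Me4NBH(OAc)3 (AcOH/MeCN, −20 °C), with hydride delivered internally from the β-oriented C4 hydroxyl, would give the 4β,6α-diol F11.
- TESOTf/2,6-lutidine would give the 4,6-bis(triethylsilyl) ether F12, and PPTS/EtOH would remove the secondary triethylsilyl group to return 16.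

Step 11. The angeloyl group may isomerise to the tigloyl (E) group during activation, or acylation of the hindered C6 hydroxyl may stall. The fallback sets out from 19 and comes back at 22; it builds the Z alkene on the ester. DCC/DMAP esterification of 19 with 2-[bis(2,2,2-trifluoroethoxy)phosphoryl]propanoic acid would give the C6 phosphonopropanoate F13. Still–Gennari olefination with acetaldehyde (KN(SiMe3)2, 18-crown-6, THF, −78 °C) would then give 22 with the Z geometry set kinetically.

**Further compounds**

F1 | step 7 | ethyl 4-(benzoyloxy)-2-diazo-3-hydroxybutanoate | CCOC(=O)C(=[N+]=[N-])C(O)COC(=O)c1ccccc1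
F2 | step 7 | ethyl 4-(benzoyloxy)-3-(dichlorophosphoryloxy)-2-diazobutanoate | CCOC(=O)C(=[N+]=[N-])C(OP(=O)(Cl)Cl)COC(=O)c1ccccc1
F3 | step 7 | ethyl (E)-4-(benzoyloxy)-2-diazobut-3-enoate | CCOC(=O)C(=[N+]=[N-])/C=C/OC(=O)c1ccccc1
F4 | step 7 | benzoyloxyvinyl analogue of cis-divinylcyclopropane 13 | CCOC(=O)[C@]1(/C=C/OC(=O)c2ccccc2)C[C@H]1C1=C(C)CC[C@@]1(O[Si](CC)(CC)CC)C(C)C
F5 | step 7 | 10α-benzoate analogue of 14 | C1C(C(=O)OCC)=C[C@@H](OC(=O)c3ccccc3)[C@@]2(C)CC[C@@](O[Si](CC)(CC)CC)(C(C)C)C2=C1
F6 | step 7 | 10α-alcohol corresponding to 14 | C1C(C(=O)OCC)=C[C@@H](O)[C@@]2(C)CC[C@@](O[Si](CC)(CC)CC)(C(C)C)C2=C1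
F7 | step 8 | 4β-alcohol from 14 (10α-OTBS kept) | C1C(C(=O)OCC)=C[C@@H](O[Si](C)(C)C(C)(C)C)[C@@]2(C)CC[C@@](O)(C(C)C)C2=C1
F8 | step 8 | 5β,6β-epoxide of F7 | O1[C@@H]2CC(C(=O)OCC)=C[C@@H](O[Si](C)(C)C(C)(C)C)[C@@]3(C)CC[C@@](O)(C(C)C)[C@@]123
F9 | step 8 | trans-fused 4β,6β-diol (5α-H) | O[C@@H]1CC(C(=O)OCC)=C[C@@H](O[Si](C)(C)C(C)(C)C)[C@@]2(C)CC[C@@](O)(C(C)C)[C@H]12
F10 | step 8 | trans-fused 4β-hydroxy 6-ketone | O=C1CC(C(=O)OCC)=C[C@@H](O[Si](C)(C)C(C)(C)C)[C@@]2(C)CC[C@@](O)(C(C)C)[C@H]12
F11 | step 8 | trans-fused 4β,6α-diol | O[C@H]1CC(C(=O)OCC)=C[C@@H](O[Si](C)(C)C(C)(C)C)[C@@]2(C)CC[C@@](O)(C(C)C)[C@H]12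
F12 | step 8 | 4β,6α-bis(triethylsilyl) ether of F11 | CC[Si](CC)(CC)O[C@H]1CC(C(=O)OCC)=C[C@@H](O[Si](C)(C)C(C)(C)C)[C@@]2(C)CC[C@@](O[Si](CC)(CC)CC)(C(C)C)[C@H]12
F13 | step 11 | 6α-{2-[bis(2,2,2-trifluoroethoxy)phosphoryl]propanoate} of 19 | CC(P(=O)(OCC(F)(F)F)OCC(F)(F)F)C(=O)O[C@H]1CC(C)=C[C@@H](O[Si](C)(C)C(C)(C)C)[C@@]2(C)CC[C@@](O[Si](CC)(CC)CC)(C(C)C)[C@H]12
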